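**Retrosynthetic overview**

- Structural basis (daucane numbering): C4 (tertiary OH, isopropyl), the ring-fusion carbon C5 and C6 form a β-hydroxy ketone once C6 is a carbonyl. The C4–C5 bond of the five-membered ring is therefore an aldol bond, and C4 and C5 can both be corrected by equilibration.
- Target ⇒ (phenol desilylation, C9 acetate by inversion, allylic hydroxylation at C9, C6 acylation, hydroxyl-directed C6 reduction) ⇒ trans-fused 4β-hydroxydauc-7-en-6-one ⇒ (retro-aldol, C4–C5) 3,6-dimethyl-6-(4-methyl-3-oxopentyl)cyclohept-2-en-1-one.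
- The diketone ⇒ copper-catalysed asymmetric conjugate addition of a ketal-masked 4-methyl-3-oxopentyl Grignard reagent to 3,6-dimethylcyclohepta-2,6-dien-1-one (sets C1, the only centre not set by the substrate) ⇒ cycloheptanone; side chain ⇒ isobutyryl chloride and ethene.
- Ring order: the seven-membered ring is bought as cycloheptanone; the five-membered ring is closed last, in the aldol step.

Key step: step 9

Remark on numbering and faces: daucane numbering is used. C1 is the quaternary ring-fusion carbon with the angular methyl, C2 and C3 are CH2, C4 carries OH and isopropyl, C5 is the ring-fusion CH, C6 carries the aroyloxy group, C7=C8 is the alkene with the methyl on C8, C9 carries the acetoxy group, and C10 is CH2. β is the face of the C1 methyl. Read this way the target is 1β-methyl, 5α-H (trans-fused), 4β-OH, 6α-aroyloxy, 9α-acetoxy, i.e. (1R,4R,5S,6S,9S).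

Assumption: the selenium dioxide oxidation of step 13 is taken to replace the pseudoaxial 9β-hydrogen by hydroxyl on the same face, so the acetate is then introduced with inversion.

**Route**

Step 1
Reactants: 1 isobutyryl chloride; 2 ethene
Product: 4 4-methylpent-1-en-3-one (isopropyl vinyl ketone), via 1-chloro-4-methylpentan-3-one 3 (not isolated)
Conditions: AlCl3, CH2Cl2, ethene (1 atm), −10 to 10 °C; H2O work-up; then Et3N, Et2O, 0 °C to rt (trace hydroquinone)
Reagents that add atoms: none
Why: Friedel–Crafts-type acylation of ethene gives the β-chloroethyl ketone, and E1cB loss of HCl with triethylamine gives the vinyl ketone, with no stereocentre formed.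

Step 2
Reactants: 4 4-methylpent-1-en-3-one
Product: 6 2-(2-bromoethyl)-5,5-dimethyl-2-(propan-2-yl)-1,3-dioxane, via 1-bromo-4-methylpentan-3-one 5 (not isolated)
Conditions: HBr (g), CH2Cl2, 0 °C; then 2,2-dimethylpropane-1,3-diol, HC(OEt)3, TsOH (cat.), rt
Reagents that add atoms: hydrogen bromide, Br; 2,2-dimethylpropane-1,3-diol, OCC(C)(C)CO
Why: conjugate hydrobromination of the enone followed by orthoformate-driven acid-catalysed ketalisation, the six-membered ketal being chosen because its β-magnesio derivative is thermally stable.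

Step 3
Reactants: 7 cycloheptanone
Product: 8 cyclohepta-2,6-dien-1-one
Conditions: IBX (2.5 equiv), DMSO/fluorobenzene, 70–75 °C
Reagents that add atoms: none
Why: IBX-mediated α,β-dehydrogenation of the ketone takes place on both sides, and limiting the oxidant and the temperature should hold the oxidation at the cross-conjugated dienone before tropone.

Step 4
Reactants: 8 cyclohepta-2,6-dien-1-one
Product: 9 6-methylcyclohept-2-en-1-one (racemic)
Conditions: Me2CuLi (from MeLi, CuI), Et2O, −78 to −40 °C; aq NH4Cl
Reagents that add atoms: lithium dimethylcuprate, [Li+].C[Cu-]C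
Why: Gilman cuprate 1,4-addition stops after one methyl because the product is a cross-conjugated dienolate, which is protonated to the conjugated enone on work-up (the new centre is racemic and is erased in step 6).

Step 5
Reactants: 9 6-methylcyclohept-2-en-1-one
Product: 10 3,6-dimethylcycloheptan-1-one (cis/trans mixture)
Conditions: Me2CuLi (from MeLi, CuI), Et2O, −78 to −20 °C; aq NH4Cl
Reagents that add atoms: lithium dimethylcuprate, [Li+].C[Cu-]C
Why: a second cuprate 1,4-addition places the second methyl, and the diastereomer mixture is immaterial since both methyl-bearing carbons become sp2 in the next step.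

Step 6
Reactants: 10 3,6-dimethylcycloheptan-1-one
Product: 11 3,6-dimethylcyclohepta-2,6-dien-1-one
Conditions: IBX (2.5 equiv), DMSO/fluorobenzene, 75 °C
Reagents that add atoms: none
Why: IBX dehydrogenation on both sides of the ketone can only give the symmetric β,β′-dimethyl dienone, since each α-methylene has a single hydrogen-bearing β-carbon.

Step 7
Reactants: 11 3,6-dimethylcyclohepta-2,6-dien-1-one; 6 2-(2-bromoethyl)-5,5-dimethyl-2-(propan-2-yl)-1,3-dioxane
Product: 13 (6S)-6-{2-[5,5-dimethyl-2-(propan-2-yl)-1,3-dioxan-2-yl]ethyl}-3,6-dimethylcyclohept-2-en-1-one, via ketal Grignard reagent 12 (not isolated)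
Conditions: 6, Mg, Et2O, rt; then 11, Cu(OTf)2 (4 mol%), chiral 1-(1-hydroxy-4-methylpentan-2-yl)-3-(2,4,6-trimethylphenyl)-4,5-dihydroimidazolium hexafluorophosphate (5 mol%, antipode giving 6S), Et2O, −30 to 0 °C; aq NH4Cl
Reagents that add atoms: none
Why: copper–N-heterocyclic-carbene-catalysed asymmetric conjugate addition of a primary alkyl Grignard reagent to a β-methyl cyclic enone builds the quaternary centre, the chiral carbene–cuprate choosing the π-face (the two enone halves of 11 are interchanged by the twofold axis through the carbonyl, so either β-carbon gives the same enantiomer), and the dienolate formed cannot take up a second alkyl group.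

Step 8
Reactants: 13 the ketal enone
Product: 14 (6S)-3,6-dimethyl-6-(4-methyl-3-oxopentyl)cyclohept-2-en-1-one
Conditions: 1 M HCl, THF, rt
Reagents that add atoms: water, O
Why: acid-catalysed ketal hydrolysis, helped by relief of strain at the hindered isopropyl ketal, frees the side-chain ketone without touching the non-epimerisable quaternary centre.

Step 9
Reactants: 14 (6S)-3,6-dimethyl-6-(4-methyl-3-oxopentyl)cyclohept-2-en-1-one
Product: 15 (1S,4R,5R)-4-hydroxydauc-7-en-6-one (trans-fused, 1β-methyl, 5α-H, 4β-OH, 4α-isopropyl)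
Conditions: KOt-Bu (0.3 equiv), t-BuOH/THF, 0 °C to rt; AcOH quench at 0 °C
Reagents that add atoms: none
Why: Substoichiometric tert-butoxide reversibly deprotonates the α′ methylene between the enone carbonyl and the quaternary carbon (daucane C5), and this cross-conjugated enolate adds to the side-chain isopropyl ketone to form C4–C5; the closest known reaction type is the base-mediated intramolecular aldol addition of 1,6-diketones to 2-acylcyclopentanols under equilibrating conditions. The five-membered ring closes in a 5-(enolexo)-exo-trig mode. C4 and C5 are both made in the reversible event, so retro-aldol and re-aldol interconvert all four diastereomers and the C1 quaternary centre alone decides the outcome: in the trans-fused 4β-hydroxy isomer the hydroxyl is hydrogen-bonded to the C6 carbonyl and the isopropyl group is both trans to the vicinal C6 substituent and anti to the 1,3-related angular methyl, an arrangement no cis-fused isomer can reach. The step needs aldol addition without E1cB dehydration to the C4=C5 enone and without γ-deprotonation that would move the C7=C8 bond out of conjugation. This is secured by the low temperature, by the catalytic base in a protic medium that reprotonates the aldolate at once, and by the substrate itself, whose quaternary C1 blocks any other enolisation on that side and favours ring closure through gem-disubstitution.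

Step 10
Reactants: 15 (1S,4R,5R)-4-hydroxydauc-7-en-6-one
Product: 16 (1S,4R,5S,6S)-dauc-7-ene-4,6-diol (4β,6α-diol)
Conditions: Me4NBH(OAc)3, MeCN/AcOH, −30 to 0 °C
Reagents that add atoms: none
Why: Evans–Saksena hydroxyl-directed reduction, in which the C4 hydroxyl exchanges onto boron and hands hydride through a chair-like six-membered transition state to the β face of the C6 carbonyl, should give the 6α (1,3-anti) alcohol by clean 1,2-reduction of the enone.

Step 11
Reactants: 17 4-hydroxybenzoic acid
Product: 19 4-[(tert-butyldimethylsilyl)oxy]benzoic acid, via silyl ester 18 (not isolated)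
Conditions: TBSCl (2.2 equiv), imidazole, DMF, rt; then AcOH/THF/H2O, rt
Reagents that add atoms: tert-butyldimethylsilyl chloride, CC(C)(C)[Si](C)(C)Cl
Why: bis-silylation followed by selective hydrolysis of the far more labile silyl ester leaves the aryl silyl ether in place.

Step 12
Reactants: 16 (1S,4R,5S,6S)-dauc-7-ene-4,6-diol; 19 4-[(tert-butyldimethylsilyl)oxy]benzoic acid
Product: 21 (1S,4R,5S,6S)-4-hydroxydauc-7-en-6-yl 4-[(tert-butyldimethylsilyl)oxy]benzoate, via acid chloride 20 (not isolated)
Conditions: 19, (COCl)2, DMF (cat.), CH2Cl2, 0 °C to rt, evaporate; then 16, Et3N, DMAP, CH2Cl2, 0 °C to rt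
Reagents that add atoms: none
Why: acid chloride formation and DMAP-catalysed acylation esterify the secondary allylic C6 hydroxyl with retention, while the hindered tertiary C4 hydroxyl does not react.

Step 13
Reactants: 21 the C6 ester
Product: 22 (1R,4R,5S,6S,9R)-4,9-dihydroxydauc-7-en-6-yl 4-[(tert-butyldimethylsilyl)oxy]benzoate (9β-alcohol)
Conditions: SeO2 (0.5 equiv), t-BuOOH, CH2Cl2, rt
Reagents that add atoms: tert-butyl hydroperoxide, CC(C)(C)OO (terminal oxidant, the oxygen being passed on through SeO2, O=[Se]=O)
Why: Riley oxidation, an ene reaction of the selenium oxidant at C7 that removes a hydrogen from the ring methylene on the more substituted alkene carbon, followed by a [2,3]-sigmatropic shift that returns oxygen to C9 and the double bond to C7=C8, should take the π-aligned pseudoaxial 9β-hydrogen and leave the hydroxyl on that same face, as in the 4β-hydroxylation of cholest-5-enes.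

Step 14
Reactants: 22 the 9β-alcohol
Product: 23 (1R,4R,5S,6S,9S)-9-acetoxy-4-hydroxydauc-7-en-6-yl 4-[(tert-butyldimethylsilyl)oxy]benzoate
Conditions: AcOH, PPh3, DIAD, THF, 0 °C to rt
Reagents that add atoms: acetic acid, CC(=O)O
Why: Mitsunobu esterification displaces the allylic oxyphosphonium at C9 by acetate in an SN2 sense with inversion, giving the pseudoequatorial 9α-acetate while the tertiary alcohol and the aryl silyl ether stay inert.

Step 15
Reactants: 23 the silyl-protected acetate
Product: 24 (1R,4R,5S,6S,9S)-9-acetoxy-4-hydroxydauc-7-en-6-yl 4-hydroxybenzoate (target)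
Conditions: KHF2, MeOH, rt
Reagents that add atoms: none
Why: fluoride cleavage of the aryl silyl ether under near-neutral conditions spares the acetate, the benzoate and the tertiary alcohol.

**Compound list**

1 | isobutyryl chloride | CC(C)C(=O)Cl | starting material
2 | ethene | C=C | starting material
3 | 1-chloro-4-methylpentan-3-one | CC(C)C(=O)CCCl | intermediate
4 | 4-methylpent-1-en-3-one | CC(C)C(=O)C=C | intermediate
5 | 1-bromo-4-methylpentan-3-one | CC(C)C(=O)CCBr | intermediate
6 | 2-(2-bromoethyl)-5,5-dimethyl-2-(propan-2-yl)-1,3-dioxane | CC(C)C1(CCBr)OCC(C)(C)CO1 | intermediate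
7 | cycloheptanone | O=C1CCCCCC1 | starting material
8 | cyclohepta-2,6-dien-1-one | O=C1C=CCCC=C1 | intermediate
9 | 6-methylcyclohept-2-en-1-one (racemic) | CC1CCC=CC(=O)C1 | intermediate
10 | 3,6-dimethylcycloheptan-1-one (cis/trans mixture) | CC1CCC(C)CC(=O)C1 | intermediate
11 | 3,6-dimethylcyclohepta-2,6-dien-1-one | CC1=CC(=O)C=C(C)CC1 | intermediate
12 | {2-[5,5-dimethyl-2-(propan-2-yl)-1,3-dioxan-2-yl]ethyl}magnesium bromide | CC(C)C1(CC[Mg]Br)OCC(C)(C)CO1 | intermediate
13 | (6S)-6-{2-[5,5-dimethyl-2-(propan-2-yl)-1,3-dioxan-2-yl]ethyl}-3,6-dimethylcyclohept-2-en-1-one | CC(C)C1(CC[C@]2(C)CCC(C)=CC(=O)C2)OCC(C)(C)CO1 | intermediate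
14 | (6S)-3,6-dimethyl-6-(4-methyl-3-oxopentyl)cyclohept-2-en-1-one | CC(C)C(=O)CC[C@]1(C)CCC(C)=CC(=O)C1 | intermediate
15 | (1S,4R,5R)-4-hydroxydauc-7-en-6-one (trans-fused, 4β-OH) | C1C[C@@]2(C)CC[C@@](O)(C(C)C)[C@@H]2C(=O)C=C1C | intermediate
16 | (1S,4R,5S,6S)-dauc-7-ene-4,6-diol (4β,6α) | C1C[C@@]2(C)CC[C@@](O)(C(C)C)[C@@H]2[C@@H](O)C=C1C | intermediate
17 | 4-hydroxybenzoic acid | O=C(O)c1ccc(O)cc1 | starting material
18 | tert-butyldimethylsilyl 4-[(tert-butyldimethylsilyl)oxy]benzoate | CC(C)(C)[Si](C)(C)OC(=O)c1ccc(O[Si](C)(C)C(C)(C)C)cc1 | intermediate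
19 | 4-[(tert-butyldimethylsilyl)oxy]benzoic acid | CC(C)(C)[Si](C)(C)Oc1ccc(C(=O)O)cc1 | intermediate
20 | 4-[(tert-butyldimethylsilyl)oxy]benzoyl chloride | CC(C)(C)[Si](C)(C)Oc1ccc(C(Cl)=O)cc1 | intermediate
21 | (1S,4R,5S,6S)-4-hydroxydauc-7-en-6-yl 4-[(tert-butyldimethylsilyl)oxy]benzoate | C1C[C@@]2(C)CC[C@@](O)(C(C)C)[C@@H]2[C@@H](OC(=O)c2ccc(O[Si](C)(C)C(C)(C)C)cc2)C=C1C | intermediate
22 | (1R,4R,5S,6S,9R)-4,9-dihydroxydauc-7-en-6-yl 4-[(tert-butyldimethylsilyl)oxy]benzoate (9β-OH) | O[C@@H]1C[C@@]2(C)CC[C@@](O)(C(C)C)[C@@H]2[C@@H](OC(=O)c2ccc(O[Si](C)(C)C(C)(C)C)cc2)C=C1C | intermediate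
23 | (1R,4R,5S,6S,9S)-9-acetoxy-4-hydroxydauc-7-en-6-yl 4-[(tert-butyldimethylsilyl)oxy]benzoate | CC(=O)O[C@H]1C[C@@]2(C)CC[C@@](O)(C(C)C)[C@@H]2[C@@H](OC(=O)c2ccc(O[Si](C)(C)C(C)(C)C)cc2)C=C1C | intermediate
24 | (1R,4R,5S,6S,9S)-9-acetoxy-4-hydroxydauc-7-en-6-yl 4-hydroxybenzoate | CC(=O)O[C@H]1C[C@@]2(C)CC[C@@](O)(C(C)C)[C@@H]2[C@@H](OC(=O)c2ccc(O)cc2)C=C1C | target

**Step count**

Total: 15 steps. Longest linear sequence: 12 steps (cycloheptanone through steps 3–10 and 12–15).

**Steps most likely to fail, with fallbacks**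

1. Step 9 (key aldol).
   - What may go wrong: the aldolate may lose water by E1cB faster than the diastereomers equilibrate; the equilibrium may rest with the open diketone or a cis-fused ketol; or base may move the C7=C8 bond out of conjugation.
   - Fallback, from 14 back to 15: the condensation is driven on purpose (KOH, MeOH, reflux) to the cross-conjugated dienone (1S)-dauca-4,7-dien-6-one F1.
   - NaBH4/CeCl3·7H2O (MeOH, −78 °C), with hydride expected anti to the angular methyl, gives the 6β-dienol F2.
   - mCPBA/NaHCO3 (CH2Cl2, 0 °C) epoxidises the electron-rich tetrasubstituted C4=C5 bond on the face of the hydroxyl to give the 4β,5β-epoxy-6β-alcohol F3.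
   - Dess–Martin periodinane gives the epoxy enone F4.
   - SmI2 (THF/MeOH, −90 °C) cleaves the C5–O bond reductively and the enolate is protonated to give 15. The C4 oxygen is then fixed irreversibly on the β face, and C5 can be adjusted through the enol alone.

2. Step 7 (asymmetric conjugate addition).
   - What may go wrong: poor π-facial discrimination on the flatter, less electrophilic cross-conjugated dienone; erosion of selectivity by the functionalised Grignard reagent; or competing 1,2-addition.
   - Fallback, from 9 and 12 back to 13: the roles are exchanged so that the methyl group, not the side chain, is transferred enantioselectively.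
   - Achiral addition of 12 to 9 (CuBr·SMe2 cat., TMSCl, THF, −78 °C) gives the silyl enol ether F5.
   - Saegusa–Ito oxidation (Pd(OAc)2, MeCN) gives 3-{2-[5,5-dimethyl-2-(propan-2-yl)-1,3-dioxan-2-yl]ethyl}-6-methylcyclohept-2-en-1-one F6.
   - Asymmetric conjugate addition of Me3Al (copper thiophene-2-carboxylate cat., chiral phosphoramidite, Et2O, −30 °C), a well-documented class for β-alkyl cycloalkenones, gives the quaternary ketone F7.
   - IBX (DMSO, 70 °C) can dehydrogenate only towards the methyl-bearing carbon, because the other α-methylene adjoins the quaternary centre, and gives 13.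

3. Step 13 (allylic hydroxylation).
   - What may go wrong: competing oxidation of the C8 methyl group; a sluggish ene reaction next to the allylic ester; or delivery of oxygen to the α face.
   - Fallback, from 15 (with 20) back to 23: the C9 oxygen is brought in at the enone stage by vinylogous oxidation.
   - TMSOTf/Et3N (CH2Cl2) gives the bis-silyl linear dienol ether F8.
   - Photooxygenation (O2, hν, tetraphenylporphyrin, −78 °C; then PPh3; then K2CO3/MeOH) adds singlet oxygen across C6/C9 anti to the angular methyl and, after collapse of the silyl peroxyketal and reduction, gives the 9α-hydroxy enone F9.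
   - Ac2O/pyridine, at a stage where C9–OH is the only secondary alcohol, gives the acetoxy enone F10.
   - Directed reduction as in step 10 gives the 9α-acetoxy-4β,6α-diol F11, and acylation with 20 (Et3N, DMAP) gives 23.
   - Should the Riley oxidation itself place the hydroxyl on the α face, that epimer, the 9α-alcohol F12, is simply acetylated (Ac2O, pyridine) to 23.

**Further compounds**

F1 | step 9 | (1S)-dauca-4,7-dien-6-one | CC1=CC(=O)C2=C(C(C)C)CC[C@]2(C)CC1
F2 | step 9 | (1S,6β)-dauca-4,7-dien-6-ol | CC1=C[C@@H](O)C2=C(C(C)C)CC[C@]2(C)CC1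
F3 | step 9 | 4β,5β-epoxydauc-7-en-6β-ol | CC1=C[C@@H](O)[C@]23O[C@@]2(C(C)C)CC[C@]3(C)CC1
F4 | step 9 | 4β,5β-epoxydauc-7-en-6-one | CC1=CC(=O)[C@]23O[C@@]2(C(C)C)CC[C@]3(C)CC1
F5 | step 7 | 3-{2-[5,5-dimethyl-2-(propan-2-yl)-1,3-dioxan-2-yl]ethyl}-6-methyl-1-(trimethylsilyloxy)cyclohept-1-ene (diastereomer mixture) | C[Si](C)(C)OC1=CC(CCC2(C(C)C)OCC(C)(C)CO2)CCC(C)C1
F6 | step 7 | 3-{2-[5,5-dimethyl-2-(propan-2-yl)-1,3-dioxan-2-yl]ethyl}-6-methylcyclohept-2-en-1-one (racemic) | O=C1C=C(CCC2(C(C)C)OCC(C)(C)CO2)CCC(C)C1
F7 | step 7 | (3S)-3-{2-[5,5-dimethyl-2-(propan-2-yl)-1,3-dioxan-2-yl]ethyl}-3,6-dimethylcycloheptan-1-one (C6 epimer mixture) | CC(C)C1(CC[C@]2(C)CCC(C)CC(=O)C2)OCC(C)(C)CO1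
F8 | step 13 | 4β,6-bis(trimethylsilyloxy)dauca-6,8-diene | CC1=CC[C@@]2(C)CC[C@@](O[Si](C)(C)C)(C(C)C)[C@@H]2C(O[Si](C)(C)C)=C1
F9 | step 13 | 4β,9α-dihydroxydauc-7-en-6-one | O[C@H]1C[C@@]2(C)CC[C@@](O)(C(C)C)[C@@H]2C(=O)C=C1C
F10 | step 13 | 9α-acetoxy-4β-hydroxydauc-7-en-6-one | CC(=O)O[C@H]1C[C@@]2(C)CC[C@@](O)(C(C)C)[C@@H]2C(=O)C=C1C
F11 | step 13 | 9α-acetoxydauc-7-ene-4β,6α-diol | CC(=O)O[C@H]1C[C@@]2(C)CC[C@@](O)(C(C)C)[C@@H]2[C@@H](O)C=C1C
F12 | step 13 | 4β,9α-dihydroxydauc-7-en-6α-yl 4-[(tert-butyldimethylsilyl)oxy]benzoate | O[C@H]1C[C@@]2(C)CC[C@@](O)(C(C)C)[C@@H]2[C@@H](OC(=O)c2ccc(O[Si](C)(C)C(C)(C)C)cc2)C=C1C
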